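**Plan**
- Target: epigallocatechin-(4β→6)-epigallocatechin 3-O-gallate. Retrosynthesis first removes fourteen O-benzyl groups and cuts the gallate ester C–O bond at lower C3.
- In pyran ring F the CH2 at lower C4 sits next to the oxygenated lower C3. This is the pattern left by hydroboration of a C3=C4 alkene in a 2H-chromene, and that alkene is cut by ring-closing metathesis.
- Further cuts: the lower O1–C2 allylic ether bond, the vinyl carbon on lower C4a, and the interflavan bond from upper C4 to lower C6.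
- Forward: rings A, C and B come intact from (−)-epigallocatechin, which is benzylated and activated at C4. Ring D (a phloroglucinol diether) is attached there, then formylated, methylenated and O-allylated, which brings in ring E. Ring F is closed last.
- Stereochemistry: upper C2 and C3 come from the chiral pool. Upper C4 is set by attack anti to the 2-aryl and 3-benzyloxy groups. Lower C2 is set by the iridium–phosphoramidite catalyst. Lower C3 is set by LiBH(s-Bu)3 reduction of the ring-F ketone anti to the lower 2-aryl group.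

Key step: step 13

**Remarks**
- Flavan numbering is used in each unit. "Upper" is the unit with rings A (benzo), C (pyran) and B (pendant aryl). "Lower" is the unit with rings D (benzo), F (pyran) and E (pendant aryl).
- 3,5-Bis(benzyloxy)phenol and 3,4,5-tris(benzyloxy)benzoic acid are taken as catalogue compounds. They are the dibenzyl ether of phloroglucinol and the tribenzyl ether of gallic acid.
- L is the BINOL-derived phosphoramidite O,O'-(1,1'-binaphthalene-2,2'-diyl) N,N-bis(1-phenylethyl)phosphoramidite. The enantiomer that gives the (S)-ether is assumed to be (Sa,Sc,Sc). This is to be confirmed on a simple 2-vinylphenol, and the mirror-image ligand is used if the sense is opposite.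
- Rotation about the upper C4–lower C6 bond is hindered. Rotamers of 7–22 are one compound each, and this rotation makes the two ortho positions of phenol 8 equivalent.

**Step 1**
Reactants: 1 (−)-epigallocatechin
Product: 2 5,7,3',4',5'-penta-O-benzyl-(−)-epigallocatechin
Conditions: BnBr (5.5 equiv), K2CO3, DMF, 0 °C→rt, argon
Reagents that add atoms: benzyl bromide, BrCc1ccccc1
Why: Williamson etherification; K2CO3 deprotonates only the five phenols, so the secondary 3-OH stays free, and the mild base at low temperature should avoid ring opening and C2 epimerisation.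

**Step 2**
Reactants: 2 5,7,3',4',5'-penta-O-benzyl-(−)-epigallocatechin
Product: 3 4β-(2-ethoxyethoxy)-5,7,3',4',5'-penta-O-benzylepigallocatechin
Conditions: DDQ (2 equiv), HOCH2CH2OEt, CH2Cl2, rt
Reagents that add atoms: 2-ethoxyethanol, CCOCCO
Why: DDQ benzylic oxidation; hydride loss from C4 is assisted by the 5- and 7-benzyloxy groups, and the alcohol traps the ring-A-stabilised cation anti to the 2-aryl and 3-hydroxyl groups (4β), a centre that is ionised again in step 5.

**Step 3**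
Reactants: 3 4β-(2-ethoxyethoxy)-5,7,3',4',5'-penta-O-benzylepigallocatechin
Product: 4 3,5,7,3',4',5'-hexa-O-benzyl-4β-(2-ethoxyethoxy)epigallocatechin
Conditions: NaH, BnBr, n-Bu4NI (cat.), DMF, 0 °C→rt
Reagents that add atoms: benzyl bromide, BrCc1ccccc1
Why: Williamson etherification of the sodium alkoxide; the C4 ether and the aryl benzyl ethers are stable to base, and the benzyl group shields the upper 3-OH from the later oxidation and acylation and leaves with the others at the end.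

**Step 4**
Reactants: 5 3,5-bis(benzyloxy)phenol
Product: 6 [3,5-bis(benzyloxy)phenoxy]triisopropylsilane
Conditions: i-Pr3SiCl, imidazole, DMF, rt
Reagents that add atoms: chlorotriisopropylsilane, CC(C)[Si](Cl)(C(C)C)C(C)C
Why: Imidazole-promoted O-silylation of a phenol; the bulky silyl ether marks the oxygen that becomes lower O1 and shields its two ortho carbons.

**Step 5**
Reactants: 4 3,5,7,3',4',5'-hexa-O-benzyl-4β-(2-ethoxyethoxy)epigallocatechin; 6 [3,5-bis(benzyloxy)phenoxy]triisopropylsilane (3 equiv)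
Product: 7 4β-[2,6-bis(benzyloxy)-4-(triisopropylsilyloxy)phenyl]-3,5,7,3',4',5'-hexa-O-benzylepigallocatechin
Conditions: Me3SiOTf (0.5 equiv), CH2Cl2, −78 °C
Reagents that add atoms: none
Why: Lewis-acid-mediated Friedel–Crafts arylation of the flavan C4 cation; the arene attacks anti to the α-oriented 2-aryl and 3-benzyloxy groups (4β, 3,4-trans), and it should react through the carbon para to the bulky silyl ether, between the two benzyloxy groups.

**Step 6**
Reactants: 7 4β-[2,6-bis(benzyloxy)-4-(triisopropylsilyloxy)phenyl]-3,5,7,3',4',5'-hexa-O-benzylepigallocatechin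
Product: 8 4β-[2,6-bis(benzyloxy)-4-hydroxyphenyl]-3,5,7,3',4',5'-hexa-O-benzylepigallocatechin
Conditions: n-Bu4NF, THF, 0 °C
Reagents that add atoms: none
Why: Fluoride cleavage of an aryl silyl ether; benzyl ethers and the interflavan bond are inert to fluoride.

**Step 7**
Reactants: 8 4β-[2,6-bis(benzyloxy)-4-hydroxyphenyl]-3,5,7,3',4',5'-hexa-O-benzylepigallocatechin
Product: 9 4β-[2,6-bis(benzyloxy)-3-formyl-4-hydroxyphenyl]-3,5,7,3',4',5'-hexa-O-benzylepigallocatechin
Conditions: MgCl2, Et3N, (CH2O)n, THF, reflux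
Reagents that add atoms: paraformaldehyde (as formaldehyde), C=O
Why: Casnati–Skattebøl ortho-formylation; the magnesium phenoxide delivers formaldehyde only to a carbon ortho to the free hydroxyl, and since the two ortho carbons are equivalent a single salicylaldehyde results, whose formyl carbon becomes lower C4.

**Step 8**
Reactants: 9 4β-[2,6-bis(benzyloxy)-3-formyl-4-hydroxyphenyl]-3,5,7,3',4',5'-hexa-O-benzylepigallocatechin
Product: 10 4β-[2,6-bis(benzyloxy)-4-hydroxy-3-vinylphenyl]-3,5,7,3',4',5'-hexa-O-benzylepigallocatechin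
Conditions: Ph3PCH3Br, KOt-Bu (3 equiv each), THF, 0 °C→rt; neutral work-up
Reagents that add atoms: methyltriphenylphosphonium bromide, [Br-].C[P+](c1ccccc1)(c1ccccc1)c1ccccc1
Why: Wittig methylenation of a salicylaldehyde; the first equivalent of ylide deprotonates the phenol and the unstabilised ylide still olefinates the phenoxide aldehyde, as known for 2-hydroxybenzaldehydes.

**Step 9**
Reactants: 11 3,4,5-tris(benzyloxy)benzaldehyde
Product: 12 ethyl (E)-3-[3,4,5-tris(benzyloxy)phenyl]acrylate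
Conditions: (EtO)2P(O)CH2CO2Et, NaH, THF, 0 °C→rt
Reagents that add atoms: triethyl phosphonoacetate, CCOC(=O)CP(=O)(OCC)OCC
Why: Horner–Wadsworth–Emmons olefination; the stabilised phosphonate anion gives the E-cinnamate.

**Step 10**
Reactants: 12 ethyl (E)-3-[3,4,5-tris(benzyloxy)phenyl]acrylate
Product: 13 (E)-3-[3,4,5-tris(benzyloxy)phenyl]prop-2-en-1-ol
Conditions: i-Bu2AlH (2.5 equiv), CH2Cl2, −78 °C; aq. KNaC4H4O6 (potassium sodium tartrate)
Reagents that add atoms: none
Why: 1,2-Reduction of an enoate by i-Bu2AlH; the alkene geometry and the benzyl ethers are untouched.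

**Step 11**
Reactants: 13 (E)-3-[3,4,5-tris(benzyloxy)phenyl]prop-2-en-1-ol
Product: 14 methyl (E)-3-[3,4,5-tris(benzyloxy)phenyl]allyl carbonate
Conditions: ClCO2Me, pyridine, CH2Cl2, 0 °C
Reagents that add atoms: methyl chloroformate, COC(Cl)=O
Why: O-Acylation of a primary allylic alcohol; the methyl carbonate is the standard leaving group for iridium-catalysed allylic substitution and supplies its own methoxide base.

**Step 12**
Reactants: 10 4β-[2,6-bis(benzyloxy)-4-hydroxy-3-vinylphenyl]-3,5,7,3',4',5'-hexa-O-benzylepigallocatechin; 14 methyl (E)-3-[3,4,5-tris(benzyloxy)phenyl]allyl carbonate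
Product: 15 4β-{2,6-bis(benzyloxy)-4-[(1S)-1-(3,4,5-tris(benzyloxy)phenyl)prop-2-en-1-yloxy]-3-vinylphenyl}-3,5,7,3',4',5'-hexa-O-benzylepigallocatechin
Conditions: [Ir(cod)Cl]2 (2 mol%), (Sa,Sc,Sc)-L (4 mol%), n-PrNH2 (catalyst activation), K3PO4, THF, 50 °C
Reagents that add atoms: none
Why: Iridium-catalysed asymmetric allylic etherification, known for 2-vinylphenols with cinnamyl carbonates; the aryloxide attacks the aryl-bearing terminus of the iridium allyl anti to the metal, and the cyclometalated iridium–phosphoramidite (catalyst control) sets the (S) centre that becomes lower C2.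

**Step 13**
Reactants: 15 4β-{2,6-bis(benzyloxy)-4-[(1S)-1-(3,4,5-tris(benzyloxy)phenyl)prop-2-en-1-yloxy]-3-vinylphenyl}-3,5,7,3',4',5'-hexa-O-benzylepigallocatechin
Product: 16 3,5,7,3',4',5'-hexa-O-benzylepigallocatechin-(4β→6)-[(2S)-5,7,3',4',5'-pentakis(benzyloxy)flav-3-ene]
Conditions: second-generation Grubbs catalyst (H2IMes)(PCy3)Cl2Ru=CHPh (5 mol%), 1,4-benzoquinone (10 mol%), CH2Cl2 (5 mM), 40 °C
Reagents that add atoms: none
Why: Ring-closing olefin metathesis: the ruthenium benzylidene exchanges onto one terminal alkene, the new alkylidene adds across the other vinyl group to a ruthenacyclobutane, and cycloreversion gives the lower C3=C4 double bond and, overall, ethylene. The closest known reaction type is the cyclisation of 2-vinylphenyl 1-arylallyl ethers to 2-aryl-2H-chromenes with the same catalyst. Ring F closes as a six-membered ring by joining two vinyl carbons held ortho to each other on ring D through O1 and C4a, so only the cis ring alkene can form. No stereocentre is created, and lower C2 from step 12 and the three upper centres are spectators. The step needs cyclisation to win over intermolecular cross-metathesis, which high dilution and the ortho arrangement secure, and it needs the allylic ether and the product alkene not to migrate, which the benzoquinone additive (a trap for ruthenium hydrides) and the mild temperature secure. The ring position is fixed by the substrate, because the vinyl group sits on the only carbon between the ether oxygen and a benzyloxy group, so only the 4→6 linked flav-3-ene can arise.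

**Step 14**
Reactants: 16 3,5,7,3',4',5'-hexa-O-benzylepigallocatechin-(4β→6)-[(2S)-5,7,3',4',5'-pentakis(benzyloxy)flav-3-ene]
Product: 18 3,5,7,3',4',5'-hexa-O-benzylepigallocatechin-(4β→6)-5,7,3',4',5'-penta-O-benzylgallocatechin, via lower C3 alkylborane 17 (not isolated)
Conditions: BH3·THF (excess), THF, 0 °C→rt; then NaOH, H2O2, H2O, 0 °C→rt
Reagents that add atoms: borane–tetrahydrofuran, B.C1CCOC1 (boron of 17); hydrogen peroxide, OO (oxygen of 18)
Why: Hydroboration–oxidation of a flav-3-ene; boron goes to lower C3 because the electron-rich ring D and the peri 5-benzyloxy group direct hydrogen to the benzylic C4, addition occurs anti to the lower C2 aryl group, and oxidation with retention gives the 2,3-trans alcohol (2R,3S; the change of the C2 descriptor is only a priority change).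

**Step 15**
Reactants: 18 3,5,7,3',4',5'-hexa-O-benzylepigallocatechin-(4β→6)-5,7,3',4',5'-penta-O-benzylgallocatechin
Product: 19 3,5,7,3',4',5'-hexa-O-benzylepigallocatechin-(4β→6)-[(2R)-5,7,3',4',5'-pentakis(benzyloxy)flavan-3-one]
Conditions: Dess–Martin periodinane, water-saturated CH2Cl2, rt; used at once
Reagents that add atoms: none
Why: Dess–Martin oxidation of the only free hydroxyl to the flavan-3-one under near-neutral conditions, known for benzylated catechins without loss of the C2 configuration.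

**Step 16**
Reactants: 19 3,5,7,3',4',5'-hexa-O-benzylepigallocatechin-(4β→6)-[(2R)-5,7,3',4',5'-pentakis(benzyloxy)flavan-3-one]
Product: 20 3,5,7,3',4',5'-hexa-O-benzylepigallocatechin-(4β→6)-5,7,3',4',5'-penta-O-benzylepigallocatechin
Conditions: LiBH(s-Bu)3 (L-Selectride), LiBr, THF, −78 °C
Reagents that add atoms: none
Why: Bulky-hydride reduction of a flavan-3-one; hydride is delivered equatorially to the face anti to the lower C2 aryl group, giving the axial 3-OH cis to that aryl group (3R), as known for the catechin-to-epicatechin inversion.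

**Step 17**
Reactants: 20 3,5,7,3',4',5'-hexa-O-benzylepigallocatechin-(4β→6)-5,7,3',4',5'-penta-O-benzylepigallocatechin; 21 3,4,5-tris(benzyloxy)benzoic acid
Product: 22 3,5,7,3',4',5'-hexa-O-benzylepigallocatechin-(4β→6)-5,7,3',4',5'-penta-O-benzylepigallocatechin 3-O-[3,4,5-tris(benzyloxy)benzoate]
Conditions: DCC, DMAP, CH2Cl2, rt
Reagents that add atoms: none
Why: Steglich esterification; the lower 3-OH is the only free hydroxyl, and the acyl transfer does not touch the carbinol centre.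

**Step 18**
Reactants: 22 3,5,7,3',4',5'-hexa-O-benzylepigallocatechin-(4β→6)-5,7,3',4',5'-penta-O-benzylepigallocatechin 3-O-[3,4,5-tris(benzyloxy)benzoate]
Product: 23 epigallocatechin-(4β→6)-epigallocatechin 3-O-gallate (gallate on the lower unit)
Conditions: H2 (1 atm), Pd(OH)2/C, THF/MeOH/H2O, rt; filtration and freeze-drying under argon
Reagents that add atoms: none
Why: Catalytic hydrogenolysis of all fourteen benzyl ethers, thirteen aryl and one alkyl; the ester, the interflavan C–C bond and the ring ethers are known to survive these conditions in galloylated proanthocyanidin dimers.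

**Compound list**
1 | (−)-epigallocatechin | O[C@@H]1Cc2c(O)cc(O)cc2O[C@@H]1c1cc(O)c(O)c(O)c1 | starting material
2 | 5,7,3',4',5'-penta-O-benzyl-(−)-epigallocatechin | O[C@@H]1Cc2c(OCc3ccccc3)cc(OCc3ccccc3)cc2O[C@@H]1c1cc(OCc2ccccc2)c(OCc2ccccc2)c(OCc2ccccc2)c1 | intermediate
3 | 4β-(2-ethoxyethoxy)-5,7,3',4',5'-penta-O-benzylepigallocatechin (2,3-cis, 3,4-trans) | CCOCCO[C@H]1c2c(OCc3ccccc3)cc(OCc3ccccc3)cc2O[C@H](c2cc(OCc3ccccc3)c(OCc3ccccc3)c(OCc3ccccc3)c2)[C@@H]1O | intermediate
4 | 3,5,7,3',4',5'-hexa-O-benzyl-4β-(2-ethoxyethoxy)epigallocatechin | CCOCCO[C@H]1c2c(OCc3ccccc3)cc(OCc3ccccc3)cc2O[C@H](c2cc(OCc3ccccc3)c(OCc3ccccc3)c(OCc3ccccc3)c2)[C@@H]1OCc1ccccc1 | intermediate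
5 | 3,5-bis(benzyloxy)phenol | Oc1cc(OCc2ccccc2)cc(OCc2ccccc2)c1 | starting material
6 | [3,5-bis(benzyloxy)phenoxy]triisopropylsilane | CC(C)[Si](Oc1cc(OCc2ccccc2)cc(OCc2ccccc2)c1)(C(C)C)C(C)C | intermediate
7 | 4β-[2,6-bis(benzyloxy)-4-(triisopropylsilyloxy)phenyl]-3,5,7,3',4',5'-hexa-O-benzylepigallocatechin | CC(C)[Si](Oc1cc(OCc2ccccc2)c([C@H]2c3c(OCc4ccccc4)cc(OCc4ccccc4)cc3O[C@H](c3cc(OCc4ccccc4)c(OCc4ccccc4)c(OCc4ccccc4)c3)[C@@H]2OCc2ccccc2)c(OCc2ccccc2)c1)(C(C)C)C(C)C | intermediate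
8 | 4β-[2,6-bis(benzyloxy)-4-hydroxyphenyl]-3,5,7,3',4',5'-hexa-O-benzylepigallocatechin | Oc1cc(OCc2ccccc2)c([C@H]2c3c(OCc4ccccc4)cc(OCc4ccccc4)cc3O[C@H](c3cc(OCc4ccccc4)c(OCc4ccccc4)c(OCc4ccccc4)c3)[C@@H]2OCc2ccccc2)c(OCc2ccccc2)c1 | intermediate
9 | 4β-[2,6-bis(benzyloxy)-3-formyl-4-hydroxyphenyl]-3,5,7,3',4',5'-hexa-O-benzylepigallocatechin | Oc1cc(OCc2ccccc2)c([C@H]2c3c(OCc4ccccc4)cc(OCc4ccccc4)cc3O[C@H](c3cc(OCc4ccccc4)c(OCc4ccccc4)c(OCc4ccccc4)c3)[C@@H]2OCc2ccccc2)c(OCc2ccccc2)c1C=O | intermediate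
10 | 4β-[2,6-bis(benzyloxy)-4-hydroxy-3-vinylphenyl]-3,5,7,3',4',5'-hexa-O-benzylepigallocatechin | Oc1cc(OCc2ccccc2)c([C@H]2c3c(OCc4ccccc4)cc(OCc4ccccc4)cc3O[C@H](c3cc(OCc4ccccc4)c(OCc4ccccc4)c(OCc4ccccc4)c3)[C@@H]2OCc2ccccc2)c(OCc2ccccc2)c1C=C | intermediate
11 | 3,4,5-tris(benzyloxy)benzaldehyde | O=Cc1cc(OCc2ccccc2)c(OCc2ccccc2)c(OCc2ccccc2)c1 | starting material
12 | ethyl (E)-3-[3,4,5-tris(benzyloxy)phenyl]acrylate | CCOC(=O)/C=C/c1cc(OCc2ccccc2)c(OCc2ccccc2)c(OCc2ccccc2)c1 | intermediate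
13 | (E)-3-[3,4,5-tris(benzyloxy)phenyl]prop-2-en-1-ol | OC/C=C/c1cc(OCc2ccccc2)c(OCc2ccccc2)c(OCc2ccccc2)c1 | intermediate
14 | methyl (E)-3-[3,4,5-tris(benzyloxy)phenyl]allyl carbonate | COC(=O)OC/C=C/c1cc(OCc2ccccc2)c(OCc2ccccc2)c(OCc2ccccc2)c1 | intermediate
15 | 4β-{2,6-bis(benzyloxy)-4-[(1S)-1-(3,4,5-tris(benzyloxy)phenyl)prop-2-en-1-yloxy]-3-vinylphenyl}-3,5,7,3',4',5'-hexa-O-benzylepigallocatechin (metathesis precursor) | C=C[C@@H](c1cc(OCc2ccccc2)c(OCc2ccccc2)c(OCc2ccccc2)c1)Oc1cc(OCc2ccccc2)c([C@H]2c3c(OCc4ccccc4)cc(OCc4ccccc4)cc3O[C@H](c3cc(OCc4ccccc4)c(OCc4ccccc4)c(OCc4ccccc4)c3)[C@@H]2OCc2ccccc2)c(OCc2ccccc2)c1C=C | intermediate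
16 | 3,5,7,3',4',5'-hexa-O-benzylepigallocatechin-(4β→6)-[(2S)-5,7,3',4',5'-pentakis(benzyloxy)flav-3-ene] (metathesis product) | C1=Cc2c(cc(OCc3ccccc3)c([C@H]3c4c(OCc5ccccc5)cc(OCc5ccccc5)cc4O[C@H](c4cc(OCc5ccccc5)c(OCc5ccccc5)c(OCc5ccccc5)c4)[C@@H]3OCc3ccccc3)c2OCc2ccccc2)O[C@@H]1c1cc(OCc2ccccc2)c(OCc2ccccc2)c(OCc2ccccc2)c1 | intermediate
17 | lower C3 alkylborane from 16 (monoalkylborane, boron trans to the lower C2 aryl group; not isolated) | B[C@H]1Cc2c(cc(OCc3ccccc3)c([C@H]3c4c(OCc5ccccc5)cc(OCc5ccccc5)cc4O[C@H](c4cc(OCc5ccccc5)c(OCc5ccccc5)c(OCc5ccccc5)c4)[C@@H]3OCc3ccccc3)c2OCc2ccccc2)O[C@@H]1c1cc(OCc2ccccc2)c(OCc2ccccc2)c(OCc2ccccc2)c1 | intermediate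
18 | 3,5,7,3',4',5'-hexa-O-benzylepigallocatechin-(4β→6)-5,7,3',4',5'-penta-O-benzylgallocatechin (lower unit 2R,3S, 2,3-trans, free 3-OH) | O[C@H]1Cc2c(cc(OCc3ccccc3)c([C@H]3c4c(OCc5ccccc5)cc(OCc5ccccc5)cc4O[C@H](c4cc(OCc5ccccc5)c(OCc5ccccc5)c(OCc5ccccc5)c4)[C@@H]3OCc3ccccc3)c2OCc2ccccc2)O[C@@H]1c1cc(OCc2ccccc2)c(OCc2ccccc2)c(OCc2ccccc2)c1 | intermediate
19 | 3,5,7,3',4',5'-hexa-O-benzylepigallocatechin-(4β→6)-[(2R)-5,7,3',4',5'-pentakis(benzyloxy)flavan-3-one] | O=C1Cc2c(cc(OCc3ccccc3)c([C@H]3c4c(OCc5ccccc5)cc(OCc5ccccc5)cc4O[C@H](c4cc(OCc5ccccc5)c(OCc5ccccc5)c(OCc5ccccc5)c4)[C@@H]3OCc3ccccc3)c2OCc2ccccc2)O[C@@H]1c1cc(OCc2ccccc2)c(OCc2ccccc2)c(OCc2ccccc2)c1 | intermediate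
20 | 3,5,7,3',4',5'-hexa-O-benzylepigallocatechin-(4β→6)-5,7,3',4',5'-penta-O-benzylepigallocatechin (lower unit 2R,3R, 2,3-cis, free 3-OH) | O[C@@H]1Cc2c(cc(OCc3ccccc3)c([C@H]3c4c(OCc5ccccc5)cc(OCc5ccccc5)cc4O[C@H](c4cc(OCc5ccccc5)c(OCc5ccccc5)c(OCc5ccccc5)c4)[C@@H]3OCc3ccccc3)c2OCc2ccccc2)O[C@@H]1c1cc(OCc2ccccc2)c(OCc2ccccc2)c(OCc2ccccc2)c1 | intermediate
21 | 3,4,5-tris(benzyloxy)benzoic acid | O=C(O)c1cc(OCc2ccccc2)c(OCc2ccccc2)c(OCc2ccccc2)c1 | starting material
22 | 3,5,7,3',4',5'-hexa-O-benzylepigallocatechin-(4β→6)-5,7,3',4',5'-penta-O-benzylepigallocatechin 3-O-[3,4,5-tris(benzyloxy)benzoate] | O=C(O[C@@H]1Cc2c(cc(OCc3ccccc3)c([C@H]3c4c(OCc5ccccc5)cc(OCc5ccccc5)cc4O[C@H](c4cc(OCc5ccccc5)c(OCc5ccccc5)c(OCc5ccccc5)c4)[C@@H]3OCc3ccccc3)c2OCc2ccccc2)O[C@@H]1c1cc(OCc2ccccc2)c(OCc2ccccc2)c(OCc2ccccc2)c1)c1cc(OCc2ccccc2)c(OCc2ccccc2)c(OCc2ccccc2)c1 | intermediate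
23 | epigallocatechin-(4β→6)-epigallocatechin 3-O-gallate (CNP0204196.2) | O=C(O[C@@H]1Cc2c(cc(O)c([C@H]3c4c(O)cc(O)cc4O[C@H](c4cc(O)c(O)c(O)c4)[C@@H]3O)c2O)O[C@@H]1c1cc(O)c(O)c(O)c1)c1cc(O)c(O)c(O)c1 | target

**Step count**
Total: 18 steps. Longest linear sequence: 14 steps from 1 (steps 1–3, 5–8, 12–18). Side branches: step 4, and steps 9–11.

**Steps most likely to fail**

Step 5. The cation may attack a ring carbon beside the silyloxy group instead of the one between the benzyloxy groups, and it may be used up in chain growth with the electron-rich ring A of another molecule. The fallback replaces steric control by symmetry. Setting out from 4, Lewis-acid arylation (BF3·OEt2, THF/CH2Cl2, −20 °C) of a large excess of phloroglucinol, whose three ring carbons are identical, should give 4β-(2,4,6-trihydroxyphenyl)-3,5,7,3',4',5'-hexa-O-benzylepigallocatechin F1. Silylation of the unhindered hydroxyl para to the flavanyl group (i-Pr3SiCl, 1 equiv, imidazole, DMF, 0 °C) should give 4β-[2,6-dihydroxy-4-(triisopropylsilyloxy)phenyl]-3,5,7,3',4',5'-hexa-O-benzylepigallocatechin F2. Benzylation of the two flanking hydroxyls (BnBr, K2CO3, acetone) comes back to the route at 7.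

Step 12. The electron-rich branched ether may re-ionise on iridium, which would erode the branched-to-linear ratio and the enantiomeric purity, and the hindered phenol may turn over slowly. The fallback makes the C–O bond from a carbinol of defined configuration instead.
- From aldehyde 11, Me2Zn-mediated addition of trimethylsilylacetylene with a ProPhenol ligand (enantiomer chosen for this sense) should give (S)-1-[3,4,5-tris(benzyloxy)phenyl]-3-(trimethylsilyl)prop-2-yn-1-ol F4.
- K2CO3 in methanol removes the silyl group to give (R)-1-[3,4,5-tris(benzyloxy)phenyl]prop-2-yn-1-ol F5. The spatial arrangement is unchanged; only the descriptor changes.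
- Setting out from phenol 10, Mitsunobu etherification with F5 (PPh3, diisopropyl azodicarboxylate, toluene, 0 °C) should proceed with inversion to 4β-{2,6-bis(benzyloxy)-4-[(1S)-1-(3,4,5-tris(benzyloxy)phenyl)prop-2-yn-1-yloxy]-3-vinylphenyl}-3,5,7,3',4',5'-hexa-O-benzylepigallocatechin F6.
- Partial hydrogenation of the terminal alkyne (H2, Pd/CaCO3 poisoned with Pb(OAc)2, quinoline, EtOAc) comes back to the route at 15.

Step 8. Olefination of the phenoxide-deactivated, doubly ortho-flanked aldehyde may be slow, and the electron-rich 2-vinylphenol may be lost by acid-triggered ortho-quinone methide formation and oligomerisation. The fallback changes the order so that no free vinylphenol is handled. Setting out from 9, the iridium-catalysed etherification of step 12 is run on the salicylaldehyde with carbonate 14 to give 4β-{2,6-bis(benzyloxy)-3-formyl-4-[(1S)-1-(3,4,5-tris(benzyloxy)phenyl)prop-2-en-1-yloxy]phenyl}-3,5,7,3',4',5'-hexa-O-benzylepigallocatechin F3. Wittig methylenation of this non-phenolic aldehyde (Ph3PCH3Br, KOt-Bu, THF, 0 °C) comes back to the route at 15.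

**Further compounds**
F1 | step 5 | 4β-(2,4,6-trihydroxyphenyl)-3,5,7,3',4',5'-hexa-O-benzylepigallocatechin | Oc1cc(O)c([C@H]2c3c(OCc4ccccc4)cc(OCc4ccccc4)cc3O[C@H](c3cc(OCc4ccccc4)c(OCc4ccccc4)c(OCc4ccccc4)c3)[C@@H]2OCc2ccccc2)c(O)c1
F2 | step 5 | 4β-[2,6-dihydroxy-4-(triisopropylsilyloxy)phenyl]-3,5,7,3',4',5'-hexa-O-benzylepigallocatechin | CC(C)[Si](Oc1cc(O)c([C@H]2c3c(OCc4ccccc4)cc(OCc4ccccc4)cc3O[C@H](c3cc(OCc4ccccc4)c(OCc4ccccc4)c(OCc4ccccc4)c3)[C@@H]2OCc2ccccc2)c(O)c1)(C(C)C)C(C)C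
F3 | step 8 | 4β-{2,6-bis(benzyloxy)-3-formyl-4-[(1S)-1-(3,4,5-tris(benzyloxy)phenyl)prop-2-en-1-yloxy]phenyl}-3,5,7,3',4',5'-hexa-O-benzylepigallocatechin | C=C[C@@H](c1cc(OCc2ccccc2)c(OCc2ccccc2)c(OCc2ccccc2)c1)Oc1cc(OCc2ccccc2)c([C@H]2c3c(OCc4ccccc4)cc(OCc4ccccc4)cc3O[C@H](c3cc(OCc4ccccc4)c(OCc4ccccc4)c(OCc4ccccc4)c3)[C@@H]2OCc2ccccc2)c(OCc2ccccc2)c1C=O
F4 | step 12 | (S)-1-[3,4,5-tris(benzyloxy)phenyl]-3-(trimethylsilyl)prop-2-yn-1-ol | C[Si](C)(C)C#C[C@@H](O)c1cc(OCc2ccccc2)c(OCc2ccccc2)c(OCc2ccccc2)c1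
F5 | step 12 | (R)-1-[3,4,5-tris(benzyloxy)phenyl]prop-2-yn-1-ol | C#C[C@@H](O)c1cc(OCc2ccccc2)c(OCc2ccccc2)c(OCc2ccccc2)c1
F6 | step 12 | 4β-{2,6-bis(benzyloxy)-4-[(1S)-1-(3,4,5-tris(benzyloxy)phenyl)prop-2-yn-1-yloxy]-3-vinylphenyl}-3,5,7,3',4',5'-hexa-O-benzylepigallocatechin | C#C[C@@H](c1cc(OCc2ccccc2)c(OCc2ccccc2)c(OCc2ccccc2)c1)Oc1cc(OCc2ccccc2)c([C@H]2c3c(OCc4ccccc4)cc(OCc4ccccc4)cc3O[C@H](c3cc(OCc4ccccc4)c(OCc4ccccc4)c(OCc4ccccc4)c3)[C@@H]2OCc2ccccc2)c(OCc2ccccc2)c1C=C
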